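## Analysis of the target

Target 15 is a furo[3,4-c]furan-1-one: a γ-butyrolactone (ring A: C1(=O), O2, C3, C3a, C6a) cis-fused along C3a–C6a to a tetrahydrofuran (ring B: C3a, C4, O5, C6, C6a). C3 carries the 3,4,5-trihydroxyphenyl ring and C6 the 3,4-dihydroxyphenyl ring. The four stereocentres are contiguous: C3 (S), C3a (R), C6a (S) and C6 (S). H3a and H6a are cis, and both aryl groups lie on the convex face, each trans to the ring bond next to it (H3/H3a trans, H6/H6a trans). The sensitive groups are the five free phenols (the pyrogallol oxidises in air, fastest under base), the two benzylic C–O bonds C3–O2 and C6–O5 (each para to a phenolic oxygen, so open to acid ionisation and to hydrogenolysis), and C6a–H, which is α to the carbonyl and β to O5, so that base can open ring B by elimination. The difficulty is that the two halves differ (lactone against ether, pyrogallol against catechol), which rules out any dimerisation logic, and that the absolute configuration has to be created from achiral material. The strategy rests on C3 and C3a: an aryl carbinol carbon and the neighbouring carbon bearing the C4H2–O arm form an anti 1,2-pair next to C6a, which together with C1 is the α-carbon of an acrylate once ring B is opened. That is the pattern left by a γ-substituted 2-alkoxycarbonyl allyl boronate adding to an aryl aldehyde. C6a and C6 need no separate control, because cis fusion is the only strain-free fusion and the aryl group at C6 prefers the convex face.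

## Retrosynthetic reasoning

15 from 14. No skeletal bond is cut. The five phenols are carried as benzyl ethers to the end and released by hydrogenolysis under neutral conditions, because the free pyrogallol and catechol would not survive the organometallic, palladium and acid steps, and because both aryl building blocks (7 and 11) are sold in this form. The forward reaction has to cleave five O–CH2 bonds and leave C3–O2 and C6–O5 alone.

14 from 12 (through 13). The O5–C6 bond is cut and C6a–H is exchanged for a C6a=C6 double bond, which opens ring B to the E-arylidene lactone 13, masked as silyl ether 12. This cut is chosen because it removes two stereocentres that look after themselves: the tether delivers oxygen from the side of C4, protonation at C6a can only give the cis-fused bicycle, and the aryl group settles on the convex face. The forward reaction must free the primary alcohol and add it across an electron-rich, aryl-conjugated enoate.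

12 from 10 and 11. The bond between C6 and the catechol ring is cut. The exocyclic methylene carbon of 10 becomes C6, and the second aryl ring arrives late as a purchased aryl bromide, which keeps the route convergent. The forward reaction is an arylation at the methylene terminus that must leave the double bond exocyclic and E.

10 from 9. The acyl bond C1–O2 is cut, giving a γ-hydroxy ester. The silyl ether on the C4 oxygen leaves only the C3 hydroxyl free, so the lactone can form in one direction. The forward reaction is a lactonisation with loss of the ester alkoxy group.

9 from 6 and 7 (key disconnection). The C3–C3a bond is cut. It joins the two stereocentres that have neither thermodynamic nor geometric help, so it is the bond worth making in a closed, catalyst-controlled transition state. Cutting C3a–C6a or C6–C6a instead would leave this anti pair to substrate control. The cut gives a purchased aldehyde and an allyl boronate whose alkene geometry encodes the anti relationship. The product has the ester one atom from the new hydroxyl and a methylene group ready for the arylation. The forward reaction must add through the γ-carbon, anti, and on one aldehyde face.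

6 from 3 and 4 (through 5). The bond between the α-carbon and the CH2B group is cut. A syn conjugate hydroalumination of ynoate 3 fixes the alkene geometry, and the vinylalane 5 is alkylated by 4 with retention.

3 from 1 (through 2). The bond between the alkyne terminus and the carboxyl carbon is cut, which is C-acylation of acetylide 2.

## Alternatives that were turned down

Alternative 1: Both benzylic C–O bonds (C3–O2 and C6–O5) are cut at once, back to the open-chain hydroxy acid A2, (2R,3R)-2-[3-(benzyloxy)-4-hydroxybenzyl]-3-[3,5-bis(benzyloxy)-4-hydroxybenzyl]-4-hydroxybutanoic acid, used as its carboxylate. In the forward step DDQ dehydrogenates both 4-hydroxybenzyl groups to para-quinone methides; the primary hydroxyl adds to the one that becomes C6 and the carboxylate to the one that becomes C3, giving the tribenzyl ether A1, which hydrogenolysis would take to 15.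
- For it: two rings and two stereocentres form in one oxidation. The pairing of nucleophile and methide is fixed by ring size, since the crossed pairing would give four-membered rings. A2 belongs to the trans-2,3-dibenzyl series, which enolate alkylation delivers reliably.
- Against it: A2 relactonises through its primary hydroxyl as soon as the carboxylate is protonated, and the reduced quinone is acidic; that removes the hydroxyl meant for ring B. The methide at the future C6 has an acidic hydrogen at C6a and can tautomerise to a cinnamate-type arylidene. Two methides must be raised on two different, easily over-oxidised phenols. C3 and C6 are set by kinetic capture with no control element beyond the neighbouring centre. The aryl units need para-free, meta-benzylated differentiation, and the two backbone stereocentres still need their own asymmetric synthesis.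
- Comparison: it is stronger on ring-forming economy. The chosen route offers in its place fully protected phenols throughout, purchased aryl building blocks and catalyst control of the absolute configuration.

Alternative 2: The C6a–C1 bond and the C1–O2 bond are cut, back to the dihydrofuran carbinol A4, (S)-{(3R)-5-[3,4-bis(benzyloxy)phenyl]-2,3-dihydrofuran-3-yl}[3,4,5-tris(benzyloxy)phenyl]methanol. In the forward step Rh(CO)2(acac) (monovalent rhodium) with a phosphinite ligand that exchanges reversibly with the carbinol oxygen adds hydrogen to C6 and a formyl group to C6a on the same face under CO/H2, and the aldehyde closes on the carbinol to lactol A3. Oxidation of A3 would give 14.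
- For it: the syn delivery fixes C6 and C6a together, stereospecifically and under kinetic control. On this point it is stronger than the chosen route, which relies on cation capture and on the stability of the exo arrangement at C6. The one-carbon unit is introduced with full atom economy.
- Against it: the alkene is a trisubstituted, aryl-conjugated cyclic enol ether, a slow hydroformylation substrate that can also be hydrogenated or isomerised by Rh–H. Exchange of the ligand with a hindered secondary benzylic alcohol is slow. A4 already contains C3 and C3a, so the hard anti pair must be made beforehand by the very kind of addition the chosen route uses. An oxidation step is added.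
- Comparison: it is longer and puts the risk on a less general step. The chosen route closes ring B with simpler operations.

Alternative 3: The C6–C6a bond and the O5–C4 bond of ring B are cut, back to 3,4-bis(benzyloxy)benzaldehyde A7 and the donor methyl 3-(acetoxymethyl)-2-(trimethylsilyl)but-3-enoate A6. In the forward step Pd2(dba)3 (zerovalent palladium) with a chiral phosphoramidite ionises A6 to an ester-bearing trimethylenemethane complex; the ester-bearing carbon adds to A7 and the alkoxide closes on the allyl terminus, giving the methylene tetrahydrofuran A5, methyl (2S,3S)-2-[3,4-bis(benzyloxy)phenyl]-4-methylideneoxolane-3-carboxylate.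
- For it: it is catalytic, enantioselective and convergent. Ring B and the C6/C6a pair form in one step from a purchased aldehyde, whereas the chosen key step closes no ring; on ring-forming power it is stronger.
- Against it: the methylene carbon of A5 must still become the aryl carbinol C3 (hydroboration, oxidation to the aldehyde level, arylmetal addition, lactonisation). C3a and C3 would then be set by substrate control, C3 with no strong bias. The ester-bearing centre is epimerisable and β to the ring oxygen. Aldehydes, and donor-substituted ones most of all, are among the less reactive acceptors for this cycloaddition.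
- Comparison: it spends the catalyst on C6/C6a, which ring fusion and convex-face preference would set anyway, and leaves C3/C3a without help. The chosen route does the reverse and is shorter.

Key step: step 3

Assumption: the (S)-enantiomer of the phosphoric acid is taken to leave the Si face of aldehyde 7 open, the sense known for this catalyst class with simple allyl and crotyl pinacolboronates and aryl aldehydes; if boronate 6 responds in the opposite sense, the (R)-acid is used with nothing else changed.

## Route

Step 1
Reactants: 1 tert-butyldimethyl(prop-2-yn-1-yloxy)silane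
Product: 3 methyl 4-[(tert-butyldimethylsilyl)oxy]but-2-ynoate, via lithium acetylide 2 (not isolated)
Conditions: n-BuLi, THF, −78 °C; ClCO2Me, −78 → 0 °C
Reagents that add atoms: methyl chloroformate, COC(=O)Cl; n-butyllithium, [Li]CCCC (lithium of 2 only)
Why: Deprotonation of the terminal alkyne and C-acylation of acetylide 2 with a chloroformate is the standard alkynoate synthesis; the silyl ether is inert to n-BuLi at −78 °C and no stereocentre is involved.

Step 2
Reactants: 3 methyl 4-[(tert-butyldimethylsilyl)oxy]but-2-ynoate; 4 2-(iodomethyl)-4,4,5,5-tetramethyl-1,3,2-dioxaborolane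
Product: 6 methyl (Z)-4-[(tert-butyldimethylsilyl)oxy]-2-[(4,4,5,5-tetramethyl-1,3,2-dioxaborolan-2-yl)methyl]but-2-enoate, via vinylalane 5 (not isolated)
Conditions: i-Bu2AlH, HMPA, THF, 0 °C; then 4, 0 °C → rt
Reagents that add atoms: diisobutylaluminium hydride, CC(C)C[AlH]CC(C)C (the Al(i-Bu)2 group of 5; only hydrogen stays in 6)
Why: Conjugate hydroalumination of an alkynoate by the i-Bu2AlH–HMPA complex places hydride on the β-carbon and aluminium on the α-carbon on the same side, without 1,2-reduction of the ester, and vinylalane 5 is alkylated at carbon by the reactive iodomethyl boronate 4 with retention. The CH2OSi group therefore ends trans to the CH2B group (Z by the sequence rules), which is the geometry the key step needs; no stereocentre is formed.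

Step 3
Reactants: 6 methyl (Z)-4-[(tert-butyldimethylsilyl)oxy]-2-[(4,4,5,5-tetramethyl-1,3,2-dioxaborolan-2-yl)methyl]but-2-enoate; 7 3,4,5-tris(benzyloxy)benzaldehyde
Product: 9 methyl (3R,4S)-3-{[(tert-butyldimethylsilyl)oxy]methyl}-4-hydroxy-2-methylidene-4-[3,4,5-tris(benzyloxy)phenyl]butanoate, via O-boryl adduct 8 (not isolated)
Conditions: (S)-TRIP [(S)-3,3'-bis(2,4,6-triisopropylphenyl)-1,1'-binaphthyl-2,2'-diyl hydrogen phosphate] (10 mol%), toluene, 4 Å MS, 0 °C → rt; aq. NaHCO3 work-up
Reagents that add atoms: none
Why: The phosphoric acid hydrogen-bonds through its P–OH to a boronate oxygen of 6 (its P=O contacting the formyl hydrogen), which raises the Lewis acidity of boron; aldehyde 7 binds to boron and the γ-carbon of 6 attacks the carbonyl carbon through a closed six-membered chair with allyl transposition, giving borate 8, which the aqueous work-up hydrolyses to 9. The closest known reactions are the chiral phosphoric acid-catalysed additions of allyl and (E)-crotyl pinacolboronates to aryl aldehydes and the Brønsted acid-accelerated additions of 2-alkoxycarbonyl allylboronates that lead to α-methylene-γ-butyrolactones. One C–C bond is formed (C3–C4 of 9, the later C3a–C3) and no ring is closed. The relative configuration is controlled by the alkene geometry of 6: the aryl group of 7 and the CH2OSi group, which is trans to the CH2B group, both sit equatorial in the chair, and that gives the anti pair. The absolute configuration at the carbinol carbon is controlled by the (S)-acid, which leaves the Si face of 7 open, and because the transition state is closed the same event fixes C3 as R. The step needs γ- over α-attack, anti over syn and one aldehyde face; the first two are secured by the cyclic transition state and by the configurational stability of the ester-conjugated alkene of 6, the third by the catalyst. Aldehyde 7 has no α-hydrogen and no ortho substituent and the silyl and benzyl ethers are inert to the weak acid; because the ester lowers the nucleophilicity of 6, room temperature and a longer time are planned than for simple allylboronates.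

Step 4
Reactants: 9 methyl (3R,4S)-3-{[(tert-butyldimethylsilyl)oxy]methyl}-4-hydroxy-2-methylidene-4-[3,4,5-tris(benzyloxy)phenyl]butanoate
Product: 10 (4R,5S)-4-{[(tert-butyldimethylsilyl)oxy]methyl}-3-methylidene-5-[3,4,5-tris(benzyloxy)phenyl]oxolan-2-one
Conditions: TsOH·H2O (10 mol%), toluene, rt
Reagents that add atoms: none
Why: Acid-catalysed lactonisation of a γ-hydroxy ester (intramolecular transesterification); only the secondary hydroxyl is free because the primary oxygen is silylated, so the lactone can form in one direction. Catalytic sulfonic acid in a non-hydroxylic solvent should leave the primary silyl ether and the benzyl ethers intact, neither stereocentre is touched, and any 10 already formed in step 3 is simply carried along.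

Step 5
Reactants: 10 (4R,5S)-4-{[(tert-butyldimethylsilyl)oxy]methyl}-3-methylidene-5-[3,4,5-tris(benzyloxy)phenyl]oxolan-2-one; 11 4-bromo-1,2-bis(benzyloxy)benzene
Product: 12 (3E,4R,5S)-3-{[3,4-bis(benzyloxy)phenyl]methylidene}-4-{[(tert-butyldimethylsilyl)oxy]methyl}-5-[3,4,5-tris(benzyloxy)phenyl]oxolan-2-one
Conditions: Pd(OAc)2 (5 mol%), [HP(t-Bu)3]BF4 (10 mol%), Cy2NMe, 1,4-dioxane, 80 °C
Reagents that add atoms: none
Why: Mizoroki–Heck arylation of an α-methylene-γ-butyrolactone: the aryl–palladium species adds to the unsubstituted methylene terminus and syn β-hydride elimination toward the benzylic hydrogen gives the aryl-conjugated E-alkene (aryl trans to the carbonyl), the usual outcome for 1,1-disubstituted acrylates and β-substituted α-methylene lactones. The bulky electron-rich phosphine allows oxidative addition of the electron-rich bromide at moderate temperature and the hindered amine strips HBr from palladium quickly, which limits Pd–H re-addition and double-bond migration; C4 and C5 are not involved.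

Step 6
Reactants: 12 (3E,4R,5S)-3-{[3,4-bis(benzyloxy)phenyl]methylidene}-4-{[(tert-butyldimethylsilyl)oxy]methyl}-5-[3,4,5-tris(benzyloxy)phenyl]oxolan-2-one
Product: 14 (3S,3aR,6S,6aS)-6-[3,4-bis(benzyloxy)phenyl]-3-[3,4,5-tris(benzyloxy)phenyl]tetrahydro-1H,3H-furo[3,4-c]furan-1-one, via hydroxy lactone 13 (not isolated)
Conditions: TFA/CH2Cl2/H2O (20:80:1), 0 °C → rt
Reagents that add atoms: none
Why: Aqueous trifluoroacetic acid removes the primary silyl ether and then protonates the electron-rich arylidene lactone, so that C6 gains benzylic cation character stabilised by the para benzyloxy group and is captured by the C4 hydroxyl; this is an acid-catalysed intramolecular oxa-conjugate addition (hydroalkoxylation of an electron-rich cinnamate-type alkene), formally 5-endo-trig but running through a cation whose C6–C6a bond can rotate. C3 should not ionise, because its 3,4,5-trialkoxyphenyl ring has a twisted para oxygen flanked by two meta oxygens. The tether delivers oxygen from the side of C4, protonation at C6a can only give the cis-fused bicycle, and the aryl group at C6 takes the convex position trans to C1, which is both the result of anti addition to the E-alkene and the more stable arrangement under reversible closure.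

Step 7
Reactants: 14 (3S,3aR,6S,6aS)-6-[3,4-bis(benzyloxy)phenyl]-3-[3,4,5-tris(benzyloxy)phenyl]tetrahydro-1H,3H-furo[3,4-c]furan-1-one
Product: 15 (3S,3aR,6S,6aS)-6-(3,4-dihydroxyphenyl)-3-(3,4,5-trihydroxyphenyl)tetrahydro-1H,3H-furo[3,4-c]furan-1-one
Conditions: H2 (1 atm), 10% Pd/C, THF/MeOH (1:1), rt
Reagents that add atoms: none
Why: Hydrogenolysis of five aryl benzyl ethers over palladium on carbon under neutral conditions; primary benzyl aryl ethers cleave much faster than the two secondary benzylic C–O bonds of the bicycle, so the reaction is stopped at the calculated hydrogen uptake. No stereocentre is touched and the air-sensitive pyrogallol is released without base.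

## Compound list

1 | tert-butyldimethyl(prop-2-yn-1-yloxy)silane | C#CCO[Si](C)(C)C(C)(C)C | starting material
2 | {3-[(tert-butyldimethylsilyl)oxy]prop-1-yn-1-yl}lithium | [Li]C#CCO[Si](C)(C)C(C)(C)C | intermediate
3 | methyl 4-[(tert-butyldimethylsilyl)oxy]but-2-ynoate | COC(=O)C#CCO[Si](C)(C)C(C)(C)C | intermediate
4 | 2-(iodomethyl)-4,4,5,5-tetramethyl-1,3,2-dioxaborolane | ICB1OC(C)(C)C(C)(C)O1 | starting material
5 | methyl (E)-4-[(tert-butyldimethylsilyl)oxy]-2-(diisobutylalumanyl)but-2-enoate (aluminium cis to the β-hydrogen) | COC(=O)/C([Al](CC(C)C)CC(C)C)=C\CO[Si](C)(C)C(C)(C)C | intermediate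
6 | methyl (Z)-4-[(tert-butyldimethylsilyl)oxy]-2-[(4,4,5,5-tetramethyl-1,3,2-dioxaborolan-2-yl)methyl]but-2-enoate | COC(=O)/C(CB1OC(C)(C)C(C)(C)O1)=C\CO[Si](C)(C)C(C)(C)C | intermediate
7 | 3,4,5-tris(benzyloxy)benzaldehyde | O=Cc1cc(OCc2ccccc2)c(OCc2ccccc2)c(OCc2ccccc2)c1 | starting material
8 | methyl (3R,4S)-3-{[(tert-butyldimethylsilyl)oxy]methyl}-2-methylidene-4-[(4,4,5,5-tetramethyl-1,3,2-dioxaborolan-2-yl)oxy]-4-[3,4,5-tris(benzyloxy)phenyl]butanoate | CC1(C)OB(O[C@H](c2cc(OCc3ccccc3)c(OCc3ccccc3)c(OCc3ccccc3)c2)[C@@H](CO[Si](C)(C)C(C)(C)C)C(=C)C(=O)OC)OC1(C)C | intermediate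
9 | methyl (3R,4S)-3-{[(tert-butyldimethylsilyl)oxy]methyl}-4-hydroxy-2-methylidene-4-[3,4,5-tris(benzyloxy)phenyl]butanoate | O[C@H](c1cc(OCc2ccccc2)c(OCc2ccccc2)c(OCc2ccccc2)c1)[C@@H](CO[Si](C)(C)C(C)(C)C)C(=C)C(=O)OC | intermediate
10 | (4R,5S)-4-{[(tert-butyldimethylsilyl)oxy]methyl}-3-methylidene-5-[3,4,5-tris(benzyloxy)phenyl]oxolan-2-one | O=C1O[C@H](c2cc(OCc3ccccc3)c(OCc3ccccc3)c(OCc3ccccc3)c2)[C@@H](CO[Si](C)(C)C(C)(C)C)C1=C | intermediate
11 | 4-bromo-1,2-bis(benzyloxy)benzene | Brc1ccc(OCc2ccccc2)c(OCc2ccccc2)c1 | starting material
12 | (3E,4R,5S)-3-{[3,4-bis(benzyloxy)phenyl]methylidene}-4-{[(tert-butyldimethylsilyl)oxy]methyl}-5-[3,4,5-tris(benzyloxy)phenyl]oxolan-2-one | O=C1O[C@H](c2cc(OCc3ccccc3)c(OCc3ccccc3)c(OCc3ccccc3)c2)[C@@H](CO[Si](C)(C)C(C)(C)C)/C1=C\c2ccc(OCc3ccccc3)c(OCc3ccccc3)c2 | intermediate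
13 | (3E,4R,5S)-3-{[3,4-bis(benzyloxy)phenyl]methylidene}-4-(hydroxymethyl)-5-[3,4,5-tris(benzyloxy)phenyl]oxolan-2-one | O=C1O[C@H](c2cc(OCc3ccccc3)c(OCc3ccccc3)c(OCc3ccccc3)c2)[C@@H](CO)/C1=C\c2ccc(OCc3ccccc3)c(OCc3ccccc3)c2 | intermediate
14 | (3S,3aR,6S,6aS)-6-[3,4-bis(benzyloxy)phenyl]-3-[3,4,5-tris(benzyloxy)phenyl]tetrahydro-1H,3H-furo[3,4-c]furan-1-one | O=C1O[C@H](c2cc(OCc3ccccc3)c(OCc3ccccc3)c(OCc3ccccc3)c2)[C@H]2CO[C@H](c3ccc(OCc4ccccc4)c(OCc4ccccc4)c3)[C@@H]12 | intermediate
15 | (3S,3aR,6S,6aS)-6-(3,4-dihydroxyphenyl)-3-(3,4,5-trihydroxyphenyl)tetrahydro-1H,3H-furo[3,4-c]furan-1-one | O=C1O[C@H](c2cc(O)c(O)c(O)c2)[C@H]2CO[C@H](c3ccc(O)c(O)c3)[C@@H]12 | target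

## Step count and least certain steps

Total step count: 7. Longest linear sequence: 7 steps (1 to 15); 4, 7 and 11 enter as purchased.

**Step 3 (key step).** The most likely failure is insufficient activation: the ester lowers the nucleophilicity of 6, the para oxygen lowers the electrophilicity of 7, and the phosphoric acid is a weak acid. Conversion may then be slow, and warming would let the uncatalysed, racemic pathway compete and erode the enantioselectivity; the facial sense itself rests on analogy. The fallback moves the chirality into an ester auxiliary and uses a Lewis acid to bring about the addition. It sets out from 1 and comes back at 10.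
- Acetylide 2 is carboxylated with CO2 to 4-[(tert-butyldimethylsilyl)oxy]but-2-ynoic acid F1.
- F1 is esterified with the required enantiomer of 8-phenylmenthol (DCC, DMAP) to the 8-phenylmenthyl ynoate F2.
- The hydroalumination and alkylation of step 2 with 4 convert F2 into the 8-phenylmenthyl allyl boronate F3.
- Sc(OTf)3-catalysed addition of F3 to 7 at low temperature passes through the same closed chair; the auxiliary's phenyl ring shields one face of the enoate, and the product is the borate adduct F4.
- Catalytic TsOH lactonises F4 with expulsion of the auxiliary alcohol to give 10.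

Which enantiomer of the auxiliary delivers the (4R,5S)-lactone is settled on a test run.

**Step 6.** Three processes may interfere. The ring closure may be slow, because its geometry is 5-endo and it needs cation character at C6. The new benzylic ether may re-ionise, with loss of configurational integrity at C6 or Friedel–Crafts capture of the cation by one of the electron-rich rings. Benzyl ethers may be lost slowly in the acid. The fallback replaces the proton by a halonium ion and sets C6 by a stereospecific anti addition. It sets out from 12 and comes back at 14.
- 12 is desilylated with HF·pyridine in THF and 13 is isolated.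
- N-bromosuccinimide in MeCN at 0 °C effects a bromoetherification in which the hydroxyl opens the bromonium ion at the benzylic carbon, giving the 6a-bromo furofuranone F5.
- Bu3SnH with AIBN in toluene at 80 °C removes the bromine by a radical chain. The C6a radical can only take up hydrogen to give the cis-fused bicycle, and a radical is used because a metal enolate would expel O5.

**Step 5.** β-Hydride elimination into the ring (toward C4–H), or migration of the new double bond into the ring by Pd–H re-addition, would erase the C4 stereocentre; oxidative addition of the electron-rich bromide may also be slow at a temperature that keeps the alkene in place. The fallback is a base-free oxidative Heck arylation from 10 to 12 with 3,4-bis(benzyloxy)phenylboronic acid, Pd(OAc)2 (divalent palladium), 2,9-dimethyl-1,10-phenanthroline and O2 in MeCN at rt to 50 °C. It enters the cycle by transmetalation and not by oxidative addition, and runs at a temperature where Pd–H isomerisation is slower. This fallback makes no new compound (F0).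

**Step 7.** Over-reduction is the risk: once the phenols are free, the benzylic C–O bonds C6–O5 and C3–O2 become open to hydrogenolysis, which would open ring B or the lactone. The fallback from 14 to 15 is a non-reductive dealkylation with BCl3 and pentamethylbenzene in CH2Cl2 at −78 °C, in which the benzyl groups are transferred to the arene scavenger. This fallback makes no new compound (F0).

## Further compounds

F1 | step 3 | 4-[(tert-butyldimethylsilyl)oxy]but-2-ynoic acid | OC(=O)C#CCO[Si](C)(C)C(C)(C)C
F2 | step 3 | 8-phenylmenthyl 4-[(tert-butyldimethylsilyl)oxy]but-2-ynoate (one enantiomer; auxiliary stereocentres left unspecified in the SMILES of F2–F4) | CC(C)(c1ccccc1)C1CCC(C)CC1OC(=O)C#CCO[Si](C)(C)C(C)(C)C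
F3 | step 3 | 8-phenylmenthyl (Z)-4-[(tert-butyldimethylsilyl)oxy]-2-[(4,4,5,5-tetramethyl-1,3,2-dioxaborolan-2-yl)methyl]but-2-enoate | CC(C)(c1ccccc1)C1CCC(C)CC1OC(=O)/C(CB2OC(C)(C)C(C)(C)O2)=C\CO[Si](C)(C)C(C)(C)C
F4 | step 3 | 8-phenylmenthyl (3R,4S)-3-{[(tert-butyldimethylsilyl)oxy]methyl}-2-methylidene-4-[(4,4,5,5-tetramethyl-1,3,2-dioxaborolan-2-yl)oxy]-4-[3,4,5-tris(benzyloxy)phenyl]butanoate | CC(C)(c1ccccc1)C1CCC(C)CC1OC(=O)C(=C)[C@H](CO[Si](C)(C)C(C)(C)C)[C@H](OB2OC(C)(C)C(C)(C)O2)c2cc(OCc3ccccc3)c(OCc3ccccc3)c(OCc3ccccc3)c2
F5 | step 6 | (3S,3aR,6R,6aR)-6a-bromo-6-[3,4-bis(benzyloxy)phenyl]-3-[3,4,5-tris(benzyloxy)phenyl]tetrahydro-1H,3H-furo[3,4-c]furan-1-one | O=C1O[C@H](c2cc(OCc3ccccc3)c(OCc3ccccc3)c(OCc3ccccc3)c2)[C@H]2CO[C@H](c3ccc(OCc4ccccc4)c(OCc4ccccc4)c3)[C@@]12Br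
F0 | step 5 | none | none
F0 | step 7 | none | none
A1 | alternative 1 | (3S,3aR,6S,6aS)-6-[3-(benzyloxy)-4-hydroxyphenyl]-3-[3,5-bis(benzyloxy)-4-hydroxyphenyl]tetrahydro-1H,3H-furo[3,4-c]furan-1-one | O=C1O[C@H](c3cc(OCc4ccccc4)c(O)c(OCc4ccccc4)c3)[C@H]2CO[C@H](c3ccc(O)c(OCc4ccccc4)c3)[C@@H]12
A2 | alternative 1 | (2R,3R)-2-[3-(benzyloxy)-4-hydroxybenzyl]-3-[3,5-bis(benzyloxy)-4-hydroxybenzyl]-4-hydroxybutanoic acid | OC(=O)[C@H](Cc1ccc(O)c(OCc2ccccc2)c1)[C@H](CO)Cc1cc(OCc2ccccc2)c(O)c(OCc2ccccc2)c1
A3 | alternative 2 | (3S,3aR,6S,6aS)-6-[3,4-bis(benzyloxy)phenyl]-3-[3,4,5-tris(benzyloxy)phenyl]hexahydrofuro[3,4-c]furan-1-ol (both C1 epimers) | OC1O[C@H](c3cc(OCc4ccccc4)c(OCc4ccccc4)c(OCc4ccccc4)c3)[C@H]2CO[C@H](c3ccc(OCc4ccccc4)c(OCc4ccccc4)c3)[C@@H]12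
A4 | alternative 2 | (S)-{(3R)-5-[3,4-bis(benzyloxy)phenyl]-2,3-dihydrofuran-3-yl}[3,4,5-tris(benzyloxy)phenyl]methanol | O[C@H](c1cc(OCc2ccccc2)c(OCc2ccccc2)c(OCc2ccccc2)c1)[C@H]1COC(c2ccc(OCc3ccccc3)c(OCc3ccccc3)c2)=C1
A5 | alternative 3 | methyl (2S,3S)-2-[3,4-bis(benzyloxy)phenyl]-4-methylideneoxolane-3-carboxylate | C=C1CO[C@H](c3ccc(OCc4ccccc4)c(OCc4ccccc4)c3)[C@H]1C(=O)OC
A6 | alternative 3 | methyl 3-(acetoxymethyl)-2-(trimethylsilyl)but-3-enoate (racemic) | COC(=O)C([Si](C)(C)C)C(=C)COC(C)=O
A7 | alternative 3 | 3,4-bis(benzyloxy)benzaldehyde | O=Cc1ccc(OCc2ccccc2)c(OCc2ccccc2)c1
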